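**Plan**

1. Retrosynthesis: the exocyclic C3=CH2 bond is cut first, then the ring O1–C5 bond, then the C3–C4 bond (enolate plus bromoacetate) and the acyl–auxiliary bond. This leaves 16-hydroxyhexadecanoic acid, tert-butyl bromoacetate and (S)-4-benzyl-2-oxazolidinone.
2. Enabling feature: with the lactone numbered O1, C2 (C=O), C3, C4 (CO2H-bearing), C5 (chain-bearing), opening O1–C5 gives a 2-alkylsuccinic acid. In it C5 is the only chain CH2 that is β to the C4 carboxyl and γ to the C2 carboxyl, so a carboxylate-directed C–H oxygenation can close the single ring.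
3. Forward order: the C16 hydroxy acid supplies C4, C5 and the whole side chain; the C2–C3 acetic arm is joined by auxiliary-controlled alkylation; the lactone ring then arises by O1–C5 bond formation; the methylene carbon is added to C3 last.
4. Stereochemistry: C4 comes from the (S)-oxazolidinone (Evans alkylation, R diacid). C5 is set in the lactonisation by 1,2-induction from C4 (trans), giving C4 (S), C5 (R).

Key step: step 6

Remark on numbering: ring positions in the prose follow the lactone numbering above; the systematic names count the same ring as a tetrahydrofuran, so lactone C5/C4/C3 appear there as C2/C3/C4.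
Remark on the acetate: a primary acetate is assumed not to survive the hot magnesium methoxide medium of step 7. It therefore serves as the alcohol protecting group through step 6 and is put back in step 9.

**Route**

Step 1
Reactants: 1 16-hydroxyhexadecanoic acid
Product: 3 16-acetoxyhexadecanoic acid, via mixed acetic anhydride 2 (not isolated)
Conditions: Ac2O (3 equiv), pyridine, 4-(dimethylamino)pyridine (cat.), rt; then H2O, rt
Reagents that add atoms: acetic anhydride, CC(=O)OC(C)=O
Why: O-acetylation of the primary alcohol by nucleophilic catalysis; the carboxyl group is acylated in passing to mixed anhydride 2, which the aqueous quench hydrolyses back to the free acid.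

Step 2
Reactants: 3 16-acetoxyhexadecanoic acid; 4 (S)-4-benzyl-2-oxazolidinone
Product: 6 (S)-3-(16-acetoxyhexadecanoyl)-4-benzyloxazolidin-2-one, via mixed pivalic anhydride 5 (not isolated)
Conditions: t-BuCOCl, Et3N, THF, −20 °C; then LiCl, 4, rt
Reagents that add atoms: pivaloyl chloride, CC(C)(C)C(=O)Cl (held only in 5)
Why: N-acylation of the oxazolidinone through a mixed pivalic anhydride (LiCl/Et3N protocol), in which the hindered pivaloyl carbonyl steers attack to the fatty acyl carbonyl and no strong base touches the acetate.

Step 3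
Reactants: 6 (S)-3-(16-acetoxyhexadecanoyl)-4-benzyloxazolidin-2-one; 7 tert-butyl bromoacetate
Product: 9 tert-butyl (R)-17-acetoxy-3-[(S)-4-benzyl-2-oxooxazolidine-3-carbonyl]heptadecanoate, via sodium (Z)-enolate 8 (not isolated)
Conditions: NaN(SiMe3)2 (1.1 equiv), THF, −78 °C; then 7 (3 equiv), −78 to −40 °C
Reagents that add atoms: sodium bis(trimethylsilyl)amide, [Na+].C[Si](C)(C)[N-][Si](C)(C)C (sodium held only in 8)
Why: Evans asymmetric alkylation, in which the chelated (Z)-enolate 8 is attacked by the activated bromide on the face opposite the benzyl group, setting the R centre (lactone C4), while one equivalent of base at −78 °C should not enolise the far less acidic acetate.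

Step 4
Reactants: 9 tert-butyl (R)-17-acetoxy-3-[(S)-4-benzyl-2-oxooxazolidine-3-carbonyl]heptadecanoate
Product: 11 (R)-16-acetoxy-2-(2-tert-butoxy-2-oxoethyl)hexadecanoic acid, via peroxy acid 10 (not isolated)
Conditions: LiOH (2 equiv), 30% H2O2 (4 equiv), THF/H2O 3:1, 0 °C; then aq. Na2SO3; then 1 M HCl
Reagents that add atoms: hydrogen peroxide (as LiOOH), OO
Why: Evans hydroperoxide cleavage, in which HOO− attacks the exocyclic imide carbonyl to give peroxy acid 10 (reduced by sulfite) without epimerising the α-centre, while the tert-butyl ester and, at 0 °C, the primary acetate should survive because alkyl esters return HOO− from their tetrahedral adducts.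

Step 5
Reactants: 11 (R)-16-acetoxy-2-(2-tert-butoxy-2-oxoethyl)hexadecanoic acid
Product: 12 (R)-2-(14-acetoxytetradecyl)succinic acid
Conditions: CF3CO2H/CH2Cl2 1:1, rt
Reagents that add atoms: none
Why: acidolysis of the tert-butyl ester (E1 loss of the tert-butyl cation as isobutene), conditions under which the primary acetate and the stereocentre are stable.

Step 6
Reactants: 12 (R)-2-(14-acetoxytetradecyl)succinic acid
Product: 13 (2R,3S)-2-(13-acetoxytridecyl)-5-oxotetrahydrofuran-3-carboxylic acid (trans)
Conditions: Pd(OAc)2 (10 mol%), bidentate quinoline–pyridone ligand (12 mol%), t-BuOOH (70% aq., 2 equiv), CsOAc (1 equiv), (CF3)2CHOH, 60 °C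
Reagents that add atoms: none
Why: Proposed new method: the carboxylate on C4 binds ligand-bound divalent palladium and one C5–H bond is cleaved by concerted metalation–deprotonation to a five-membered palladacycle (the six-membered palladacycle of the C2 carboxylate reaches the same carbon), t-BuOOH oxidises this to a tetravalent palladium alkyl, and the C2 carboxylate then forms the O1–C5 bond; the closest known reaction type is the palladium-catalysed β- and γ-methylene C–H lactonisation of free aliphatic mono- and dicarboxylic acids with pyridone-type ligands and peroxide oxidants. The one ring closes in a 5-exo-tet manner, either by backside displacement of tetravalent palladium at C5 by the C2 carboxylate (from the five-membered palladacycle) or by C–O reductive elimination with retention (from the six-membered one). The new C5 stereocentre is controlled by the existing C4 centre: in the five-membered palladacycle the chain lies trans to the CH2CO2H arm and inversion delivers the trans lactone, and in the six-membered palladacycle the chain lies trans to the C4 carboxyl and retention delivers the same (2R,3S) isomer. Site selectivity among the fourteen chain methylenes is secured because only C5 is within reach of both carboxylates, so it alone can be palladated through a small ring and then captured as an unstrained γ-lactone, whereas the C3 methylene, also β to the C4 carboxyl, could only give a β-lactone or an alkene. Rapid oxidation by the hydroperoxide and the rigid bidentate ligand are counted on to outrun β-hydride elimination, which towards C4 would give an alkylidenesuccinic acid and erase the C4 configuration. The acetate, the free acids and the saturated chain are inert to the oxidant, and what is untested is the diastereocontrol exerted by a neighbouring carboxyl-bearing stereocentre.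

Step 7
Reactants: 13 (2R,3S)-2-(13-acetoxytridecyl)-5-oxotetrahydrofuran-3-carboxylic acid
Product: 15 (2R,3S)-2-(13-hydroxytridecyl)-5-oxotetrahydrofuran-3,4-dicarboxylic acid (C4 epimers), via magnesium dicarboxylate 14 (not isolated)
Conditions: MeOMgOCO2Me (2 M in DMF, large excess), 130 °C; then cold 6 M HCl
Reagents that add atoms: methyl magnesium carbonate, CO[Mg]OC(=O)OC
Why: Stiles carboxylation, in which the reagent enolises lactone C3 and traps the enolate with CO2 as the chelated magnesium salt 14, a standard operation on trans-paraconic acids that leaves C4 and C5 untouched; the same magnesium methoxide medium transesterifies the primary acetate, so excess reagent is used to complete both events.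

Step 8
Reactants: 15 (2R,3S)-2-(13-hydroxytridecyl)-5-oxotetrahydrofuran-3,4-dicarboxylic acid
Product: 17 (2R,3S)-2-(13-hydroxytridecyl)-4-methylene-5-oxotetrahydrofuran-3-carboxylic acid, via Mannich base 16 (not isolated)
Conditions: 37% aq. HCHO, PhNHMe, NaOAc, AcOH, rt
Reagents that add atoms: formaldehyde, C=O; N-methylaniline, CNc1ccccc1 (held only in 16)
Why: decarboxylative Mannich methylenation, in which the malonic-type acid adds to the iminium ion of formaldehyde and N-methylaniline to give 16, which loses CO2 and the amine to leave the exocyclic C3 methylene, the acetate-buffered acidic medium keeping the double bond from moving into the ring.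

Step 9
Reactants: 17 (2R,3S)-2-(13-hydroxytridecyl)-4-methylene-5-oxotetrahydrofuran-3-carboxylic acid
Product: 18 (2R,3S)-2-(13-acetoxytridecyl)-4-methylene-5-oxotetrahydrofuran-3-carboxylic acid (CNP0178400.1)
Conditions: Ac2O (1.2 equiv), Sc(OTf)3 (1 mol%), MeCN/CH2Cl2, −20 °C; then H2O
Reagents that add atoms: acetic anhydride, CC(=O)OC(C)=O
Why: Lewis-acid-catalysed acetylation of the primary alcohol with an anhydride, which is much faster than anhydride exchange at the hindered carboxylic acid and avoids amine bases that could shift the exocyclic alkene into conjugation with the C4 carboxyl and epimerise C4.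

**Compound list**

1 | 16-hydroxyhexadecanoic acid | OCCCCCCCCCCCCCCCC(=O)O | starting material
2 | acetic 16-acetoxyhexadecanoic anhydride | CC(=O)OCCCCCCCCCCCCCCCC(=O)OC(C)=O | intermediate
3 | 16-acetoxyhexadecanoic acid | CC(=O)OCCCCCCCCCCCCCCCC(=O)O | intermediate
4 | (S)-4-benzyl-2-oxazolidinone | O=C1N[C@@H](Cc2ccccc2)CO1 | starting material
5 | 16-acetoxyhexadecanoic pivalic anhydride | CC(=O)OCCCCCCCCCCCCCCCC(=O)OC(=O)C(C)(C)C | intermediate
6 | (S)-3-(16-acetoxyhexadecanoyl)-4-benzyloxazolidin-2-one | CC(=O)OCCCCCCCCCCCCCCCC(=O)N1[C@@H](Cc2ccccc2)COC1=O | intermediate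
7 | tert-butyl bromoacetate | CC(C)(C)OC(=O)CBr | starting material
8 | sodium (Z)-enolate of 6 | CC(=O)OCCCCCCCCCCCCCC/C=C(\[O-])N1[C@@H](Cc2ccccc2)COC1=O.[Na+] | intermediate
9 | tert-butyl (R)-17-acetoxy-3-[(S)-4-benzyl-2-oxooxazolidine-3-carbonyl]heptadecanoate | CC(=O)OCCCCCCCCCCCCCC[C@H](CC(=O)OC(C)(C)C)C(=O)N1[C@@H](Cc2ccccc2)COC1=O | intermediate
10 | (R)-16-acetoxy-2-(2-tert-butoxy-2-oxoethyl)hexadecaneperoxoic acid | CC(=O)OCCCCCCCCCCCCCC[C@H](CC(=O)OC(C)(C)C)C(=O)OO | intermediate
11 | (R)-16-acetoxy-2-(2-tert-butoxy-2-oxoethyl)hexadecanoic acid | CC(=O)OCCCCCCCCCCCCCC[C@H](CC(=O)OC(C)(C)C)C(=O)O | intermediate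
12 | (R)-2-(14-acetoxytetradecyl)succinic acid | CC(=O)OCCCCCCCCCCCCCC[C@H](CC(=O)O)C(=O)O | intermediate
13 | (2R,3S)-2-(13-acetoxytridecyl)-5-oxotetrahydrofuran-3-carboxylic acid | C1C(=O)O[C@H](CCCCCCCCCCCCCOC(C)=O)[C@H]1C(=O)O | intermediate
14 | magnesium (2R,3S)-2-(13-hydroxytridecyl)-5-oxotetrahydrofuran-3,4-dicarboxylate (C4 epimers) | [Mg+2].[O-]C(=O)C1C(=O)O[C@H](CCCCCCCCCCCCCO)[C@H]1C([O-])=O | intermediate
15 | (2R,3S)-2-(13-hydroxytridecyl)-5-oxotetrahydrofuran-3,4-dicarboxylic acid (C4 epimers) | OC(=O)C1C(=O)O[C@H](CCCCCCCCCCCCCO)[C@H]1C(=O)O | intermediate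
16 | (2R,3S)-2-(13-hydroxytridecyl)-4-{[methyl(phenyl)amino]methyl}-5-oxotetrahydrofuran-3,4-dicarboxylic acid (C4 epimers) | CN(CC1(C(=O)O)C(=O)O[C@H](CCCCCCCCCCCCCO)[C@H]1C(=O)O)c1ccccc1 | intermediate
17 | (2R,3S)-2-(13-hydroxytridecyl)-4-methylene-5-oxotetrahydrofuran-3-carboxylic acid | C=C1C(=O)O[C@H](CCCCCCCCCCCCCO)[C@H]1C(=O)O | intermediate
18 | (2R,3S)-2-(13-acetoxytridecyl)-4-methylene-5-oxotetrahydrofuran-3-carboxylic acid | C=C1C(=O)O[C@H](CCCCCCCCCCCCCOC(C)=O)[C@H]1C(=O)O | target

**Step count and risks**

Total step count: 9. Longest linear sequence: 9 steps (1 to 18).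

Steps most likely to fail:

Step 6 (the new method). Palladation may occur at the C3 methylene instead of C5. The C5 palladium alkyl may undergo β-hydride elimination before oxidation, which through re-addition would erode the C4 configuration. The two diastereotopic C5–H bonds may be poorly discriminated; a cis lactone cannot be repaired by epimerising C4 without crossing into the enantiomeric series.
Fallback, from 4 back to 13, by known chemistry: 4 is N-acylated with methyl 4-chloro-4-oxobutanoate (Et3N, cat. 4-(dimethylamino)pyridine, CH2Cl2) to methyl 4-[(S)-4-benzyl-2-oxooxazolidin-3-yl]-4-oxobutanoate F1. Bu2BOTf/i-Pr2NEt (CH2Cl2, −78 to 0 °C) converts it into the dibutylboron (Z)-enolate F2. The aldehyde partner is prepared from commercial tetradecane-1,14-diol by monoacetylation to 14-hydroxytetradecyl acetate F3 and Dess–Martin oxidation to 14-acetoxytetradecanal F4. Evans syn aldol addition of F2 to F4 should give methyl (3S,4R)-17-acetoxy-3-[(S)-4-benzyl-2-oxooxazolidine-3-carbonyl]-4-hydroxyheptadecanoate F5. This lactonises onto its methyl ester on work-up or with catalytic TsOH to the trans lactone imide (S)-4-benzyl-3-[(2R,3S)-2-(13-acetoxytridecyl)-5-oxotetrahydrofuran-3-carbonyl]oxazolidin-2-one F6. LiOH/H2O2 at 0 °C, through the peroxy acid (2R,3S)-2-(13-acetoxytridecyl)-5-oxotetrahydrofuran-3-carboperoxoic acid F7 and a Na2SO3 quench, then releases 13. The same (S)-auxiliary serves, because the boron aldol and the sodium enolate alkylation occur on opposite enolate faces while the roles of the two carbon substituents at C4 are exchanged.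

Step 4. The terminal acetate may be partly lost to hydroperoxide or hydroxide during imide cleavage, giving a mixture.
Fallback, from 9 back to 11, sacrificing and reinstalling the acetate: the cleavage is run as in step 4, and the crude acid, whatever its acetate content, is stirred with additional LiOH in THF/H2O at room temperature (the tert-butyl ester resists). This converges on (R)-2-(2-tert-butoxy-2-oxoethyl)-16-hydroxyhexadecanoic acid F8. Ac2O/pyridine then acetylates the alcohol and forms acetic (R)-16-acetoxy-2-(2-tert-butoxy-2-oxoethyl)hexadecanoic anhydride F9, whose hydrolysis in the aqueous quench returns 11.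

Step 7. Carboxylation may be incomplete or the material may degrade at 130 °C, and methanolysis of the acetate may stop part-way. Any 18 formed early in this way passes through step 9 unchanged.
Fallback, from 13 back to 17, by enolate aminomethylation in place of carboxylation: K2CO3/MeOH removes the acetate and acidification re-closes the lactone to (2R,3S)-2-(13-hydroxytridecyl)-5-oxotetrahydrofuran-3-carboxylic acid F10. Triple deprotonation with NaN(SiMe3)2 (THF, −78 °C; alkoxide, carboxylate and lactone enolate) and trapping with dimethylmethyleneammonium iodide should give (2R,3S)-4-[(dimethylamino)methyl]-2-(13-hydroxytridecyl)-5-oxotetrahydrofuran-3-carboxylic acid F11. MeI in MeOH quaternises it to 1-[(4S,5R)-4-carboxy-5-(13-hydroxytridecyl)-2-oxotetrahydrofuran-3-yl]-N,N,N-trimethylmethanaminium iodide F12. Aqueous NaHCO3 then eliminates trimethylamine to give 17, from which step 9 follows.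

**Further compounds**

F1 | step 6 | methyl 4-[(S)-4-benzyl-2-oxooxazolidin-3-yl]-4-oxobutanoate | COC(=O)CCC(=O)N1[C@@H](Cc2ccccc2)COC1=O
F2 | step 6 | dibutylboron (Z)-enolate of F1 | COC(=O)C/C=C(\OB(CCCC)CCCC)N1[C@@H](Cc2ccccc2)COC1=O
F3 | step 6 | 14-hydroxytetradecyl acetate | CC(=O)OCCCCCCCCCCCCCCO
F4 | step 6 | 14-acetoxytetradecanal | CC(=O)OCCCCCCCCCCCCCC=O
F5 | step 6 | methyl (3S,4R)-17-acetoxy-3-[(S)-4-benzyl-2-oxooxazolidine-3-carbonyl]-4-hydroxyheptadecanoate | CC(=O)OCCCCCCCCCCCCC[C@@H](O)[C@H](CC(=O)OC)C(=O)N1[C@@H](Cc2ccccc2)COC1=O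
F6 | step 6 | (S)-4-benzyl-3-[(2R,3S)-2-(13-acetoxytridecyl)-5-oxotetrahydrofuran-3-carbonyl]oxazolidin-2-one | C1C(=O)O[C@H](CCCCCCCCCCCCCOC(C)=O)[C@H]1C(=O)N2[C@@H](Cc3ccccc3)COC2=O
F7 | step 6 | (2R,3S)-2-(13-acetoxytridecyl)-5-oxotetrahydrofuran-3-carboperoxoic acid | C1C(=O)O[C@H](CCCCCCCCCCCCCOC(C)=O)[C@H]1C(=O)OO
F8 | step 4 | (R)-2-(2-tert-butoxy-2-oxoethyl)-16-hydroxyhexadecanoic acid | OCCCCCCCCCCCCCC[C@H](CC(=O)OC(C)(C)C)C(=O)O
F9 | step 4 | acetic (R)-16-acetoxy-2-(2-tert-butoxy-2-oxoethyl)hexadecanoic anhydride | CC(=O)OCCCCCCCCCCCCCC[C@H](CC(=O)OC(C)(C)C)C(=O)OC(C)=O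
F10 | step 7 | (2R,3S)-2-(13-hydroxytridecyl)-5-oxotetrahydrofuran-3-carboxylic acid | C1C(=O)O[C@H](CCCCCCCCCCCCCO)[C@H]1C(=O)O
F11 | step 7 | (2R,3S)-4-[(dimethylamino)methyl]-2-(13-hydroxytridecyl)-5-oxotetrahydrofuran-3-carboxylic acid (C4 epimers) | CN(C)CC1C(=O)O[C@H](CCCCCCCCCCCCCO)[C@H]1C(=O)O
F12 | step 7 | 1-[(4S,5R)-4-carboxy-5-(13-hydroxytridecyl)-2-oxotetrahydrofuran-3-yl]-N,N,N-trimethylmethanaminium iodide (C3 epimers) | C[N+](C)(C)CC1C(=O)O[C@H](CCCCCCCCCCCCCO)[C@H]1C(=O)O.[I-]
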